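In this closed, stirred vessel a catalyst turns starting material into product while a protic impurity consumes starting material on the side.

    catalyst intermediate A ⇌ catalyst intermediate B (K1 = 43, k1 = 3.3 s⁻¹)
    reagent + catalyst intermediate B → catalyst intermediate C (k2 = 1400 M⁻¹ s⁻¹)
    starting material + free catalyst → catalyst intermediate A (k3 = 7200 M⁻¹ s⁻¹)
    starting material + protic impurity → quenched substrate (k4 = 15 M⁻¹ s⁻¹)
    catalyst intermediate D → free catalyst + product (k5 = 3.1 s⁻¹)
    precatalyst → free catalyst (k6 = 0.0067 s⁻¹)
    catalyst intermediate C → released group + catalyst intermediate D (k7 = 0.72 s⁻¹)

| flask | starting material | reagent | protic impurity | precatalyst | time |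
|---|---|---|---|---|---|
| oak | 20 mM | 80.0 mM | 0.600 mM | 0.16 mM | 50 s |
| larch | 20 mM | 80.0 mM | 0.800 mM | 0.16 mM | 50 s |
| alder | 20 mM | 80.0 mM | 1.20 mM | 0.16 mM | 50 s |
| maple | 20 mM | 80.0 mM | 2.00 mM | 0.16 mM | 50 s |

- "hardly changes" means that all values lie within two and a half points (for a concentration: within two and a half percent of the largest)
- run time (oak): 50 s

* [product] at the end for oak, larch, alder, maple, in this order
* the course of these numbers from the first flask to the last (falls, then rises / rises all the way / rises, then falls / hardly changes / falls all the way)

- The precatalyst is charged in a smaller amount than anything else, so I write its balance: c(precatalyst) plus the catalyst forms on the round equals 0.16 mM. Product comes from the forms on the round, and these grow as the precatalyst releases free catalyst.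
- With starting material and reagent held at their charge, their two capture steps are pseudo-first-order and wait 0.00694 s and 0.00893 s. Catalyst intermediate A waits 0.303 s to become catalyst intermediate B, catalyst intermediate C waits 1.39 s to lose the released group, and catalyst intermediate D waits 0.323 s to give product.
- Their sum is 2.03 s: this is the round time, the seconds a catalyst on the round needs for each product.
- Product goes as one over the round time, so an error in a constant passes on by that step's share of it. The loss of the released group holds 68.4 % and is the rate-limiting step, so 0.72 s⁻¹ has to be known well.
- 3.3 s⁻¹ and 3.1 s⁻¹ count for 14.9 % and 15.9 %. The two capture constants together count for 0.782 %, so they need little care.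
- 0.0067 s⁻¹ matters too: the precatalyst's half-life of 100 s is longer than the run of 50 s, so product follows an error in it nearly in proportion.
- The way back from catalyst intermediate B is slower than its capture by reagent, so 43 needs little care.
- The protic impurity enters no catalyst step. Even the whole maple charge, taken from the starting material, lengthens the round by 7.72 × 10⁻⁴ s.
- Now the number: the catalyst out of the precatalyst reaches 0.0455 mM at 50 s. I integrate that amount over the run and divide by the round time, which gives 0.592 mM in each flask. I take this as slightly high, since catalyst released in the last round time has not finished its first round, a wait short against the run.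
- The forecast gives 0.581 mM, 0.581 mM, 0.58 mM and 0.579 mM, a row that hardly changes, a little below my figure, with product “governed by the slow precatalyst release”.
- The flasks give 0.581 mM, 0.581 mM, 0.581 mM and 0.581 mM, a row that hardly changes. Starting material at the end stands at 93.9 % in oak and 86.9 % in maple. The round time also spreads the catalyst: in maple at 50.0 s, 28.5 % of the catalyst charged has left the precatalyst, and the wait at catalyst intermediate C, divided by the round time, puts 19.5 % of the charge there. Maple holds 19.4 % of the catalyst charged as catalyst intermediate C.

Its constants are made up; the result is computed.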